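**Plan**

1. Numbering follows the target SMILES: C1=C2 vinyl, C3 (Me C4), C5–C7, quaternary C8 (Me C9), C10–C11, C12=C13 (Me C14), C15–C16, C17=C18 (Me C19, C20), ring C21, C22=C23 (Me C24), C25, C26, C27, isopropenyl C28–C30.
2. Feature: C8 carries a methyl (C9), a CH2 (C10) and the ring carbon C21, which is the carbon skeleton of methacrolein. The chain atoms C7, C6 and C11, C12 on its two sides are the four carbons of a 1,3-diene, so tying C6 to C12 gives a cyclohexene that a [4+2] addition can build with C8 as its only stereocentre.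
3. Retrosynthetic cuts, in order: C17=C18 (Wittig); C28=C29; ring bonds C21–C27 and C25–C26 (Diels–Alder of a C21=C22–C23=C25 diene with but-3-en-2-one); C23=C25 and C21=C22 (olefinations); C15–C16 with C12=C13 (Johnson–Claisen) and C12–C13 (Grignard); C1=C2; C5–C6 (Wittig, then hydrogenation); C6=C12 (ozonolysis of the temporary ring); C7–C8 and C10–C11 (first Diels–Alder).
4. Forward: the temporary cyclohexene is closed first and cut open at its enol ether. The C7 arm is then lengthened to C1 and the C10 arm to a C17 ester. The real ring (C21–C27) is closed by the second [4+2], and the C17=C18 end is added last so that the 1,5-diene never meets the Lewis acid.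
5. Stereochemistry: C8 from the chiral oxazaborolidinium catalyst in the first cycloaddition; C3 from (R)-3-bromo-2-methylpropan-1-ol; C21 from the catalyst in the second cycloaddition (endo), with C27 then equilibrated to the trans ring; E-C12=C13 from the chair Claisen transition state.

Key step: step 2

Assumption: the B-o-tolyl oxazaborolidinium ions from diphenylprolinol are taken to open the Cα-Si face of boron-bound methacrolein with the (R)-catalyst (step 2) and the Cα-Si face of bound but-3-en-2-one with the (S)-catalyst (step 20), enals and enones binding in different modes; should a trial run show the other sense in either step, the antipodal catalyst is used there and nothing else changes.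

**Route**

Step 1
Reactants: 1 but-3-en-2-one
Product: 2 2-(triisopropylsilyloxy)buta-1,3-diene
Conditions: iPr3SiOTf, Et3N, Et2O, 0 °C to rt
Reagents that add atoms: triisopropylsilyl trifluoromethanesulfonate, CC(C)[Si](OS(=O)(=O)C(F)(F)F)(C(C)C)C(C)C
Why: Amine-promoted enolisation and O-silylation of the methyl ketone (silyl enol ether formation) gives the distillable 2-siloxydiene, and no stereocentre arises.

Step 2
Reactants: 2 2-(triisopropylsilyloxy)buta-1,3-diene; 3 methacrolein
Product: 4 (1R)-1-methyl-4-(triisopropylsilyloxy)cyclohex-3-ene-1-carbaldehyde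
Conditions: (R)-3,3-diphenyl-1-(o-tolyl)tetrahydro-1H,3H-pyrrolo[1,2-c][1,3,2]oxazaborole (10 mol%), HNTf2 (8 mol%), CH2Cl2, −78 °C; Et3N quench
Reagents that add atoms: none
Why: The cationic boron binds the formyl oxygen of s-trans methacrolein (with a formyl C–H···O contact), and the diene adds in a concerted, asynchronous [4+2] cycloaddition in which C10–C11 runs ahead of C7–C8. This is the cationic oxazaborolidine-catalysed enantioselective Diels–Alder reaction of 2-substituted acroleins with 2-silyloxy-1,3-dienes, a known reaction type. The temporary carbocycle (C8, C7, C6, C12, C11, C10) is closed intermolecularly as a six-membered ring by suprafacial addition on both partners. The only new stereocentre, C8, is set by the catalyst, which leaves the Cα-Si face of the bound enal open, so formyl versus methyl is what the catalyst reads. The step needs enal-face selectivity and 1,4 regiochemistry; the catalyst gives the first, and the siloxy group, which makes the diene CH2 next to the C–O carbon the nucleophilic end, gives the second. The C6=C12 enol ether that results marks which arm of C8 has two carbons and which has three.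

Step 3
Reactants: 4 (1R)-1-methyl-4-(triisopropylsilyloxy)cyclohex-3-ene-1-carbaldehyde
Product: 5 [(1R)-1-methyl-4-(triisopropylsilyloxy)cyclohex-3-en-1-yl]methanol
Conditions: NaBH4, EtOH, 0 °C
Reagents that add atoms: none
Why: Borohydride reduction of the aldehyde leaves the base-stable silyl enol ether in place, so the position of the C6=C12 bond, and with it the C8 configuration, is kept.

Step 4
Reactants: 5 [(1R)-1-methyl-4-(triisopropylsilyloxy)cyclohex-3-en-1-yl]methanol
Product: 6 tert-butyl{[(1R)-1-methyl-4-(triisopropylsilyloxy)cyclohex-3-en-1-yl]methoxy}diphenylsilane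
Conditions: tBuPh2SiCl, imidazole, DMAP (cat.), DMF, rt to 40 °C
Reagents that add atoms: tert-butyl(chloro)diphenylsilane, CC(C)(C)[Si](Cl)(c1ccccc1)c1ccccc1
Why: Imidazole-promoted silyl ether formation on the neopentyl alcohol is non-acidic and so cannot shift the enol ether double bond, and this silyl ether should outlast cold fluoride, hydride, ylides and the Claisen step.

Step 5
Reactants: 6 tert-butyl{[(1R)-1-methyl-4-(triisopropylsilyloxy)cyclohex-3-en-1-yl]methoxy}diphenylsilane
Product: 9 (4R)-4-{[tert-butyl(diphenyl)silyl]oxymethyl}-4-methyl-6-oxohexanoic acid, via methoxy hydroperoxide 7 (not isolated), via silyl ester aldehyde 8 (not isolated)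
Conditions: O3, CH2Cl2/MeOH (4:1), −78 °C (Sudan red 7B end point); Me2S, −78 °C to rt; then KF, MeOH/H2O, 0 °C; 1 M HCl to pH 3
Reagents that add atoms: ozone, [O-][O+]=O
Why: Ozonolysis of the silyl enol ether (Criegee cleavage) gives the silyl ester at C12 and a carbonyl oxide at C6 that methanol traps and Me2S reduces to the aldehyde, and fluoride then frees the acid from the labile silyl ester while the hindered silyl ether stays; the quaternary C8 cannot epimerise.

Step 6
Reactants: 9 (4R)-4-{[tert-butyl(diphenyl)silyl]oxymethyl}-4-methyl-6-oxohexanoic acid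
Product: 10 methyl (4R)-4-{[tert-butyl(diphenyl)silyl]oxymethyl}-4-methyl-6-oxohexanoate
Conditions: Me3SiCHN2, PhMe/MeOH (4:1), 0 °C
Reagents that add atoms: (trimethylsilyl)diazomethane, C[Si](C)(C)C=[N+]=[N-]
Why: Diazoalkane esterification of the acid is neutral and leaves the enolisable aldehyde alone.

Step 7
Reactants: 11 (2R)-3-bromo-2-methylpropan-1-ol
Product: 12 {[(2R)-3-bromo-2-methylpropoxy]methyl}benzene
Conditions: benzyl 2,2,2-trichloroacetimidate, TfOH (cat.), CH2Cl2/cyclohexane, 0 °C to rt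
Reagents that add atoms: benzyl 2,2,2-trichloroacetimidate, N=C(OCc1ccccc1)C(Cl)(Cl)Cl
Why: Acid-catalysed O-benzylation with the imidate avoids base, which would cyclise or eliminate the bromo alcohol, and the stereocentre is not involved.

Step 8
Reactants: 12 {[(2R)-3-bromo-2-methylpropoxy]methyl}benzene
Product: 13 [(2R)-3-(benzyloxy)-2-methylpropyl]triphenylphosphonium bromide
Conditions: PPh3, MeCN, 100 °C (sealed tube)
Reagents that add atoms: triphenylphosphine, c1ccc(cc1)P(c1ccccc1)c1ccccc1
Why: SN2 quaternisation of the phosphine by the primary bromide gives the Wittig salt, the β-branch only slowing the reaction.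

Step 9
Reactants: 10 methyl (4R)-4-{[tert-butyl(diphenyl)silyl]oxymethyl}-4-methyl-6-oxohexanoate; 13 [(2R)-3-(benzyloxy)-2-methylpropyl]triphenylphosphonium bromide
Product: 15 methyl (4R,6Z,8S)-9-(benzyloxy)-4-{[tert-butyl(diphenyl)silyl]oxymethyl}-4,8-dimethylnon-6-enoate, via phosphorus ylide 14 (not isolated)
Conditions: 13, NaN(SiMe3)2, THF, 0 °C; then 10, −78 °C to rt
Reagents that add atoms: none
Why: Wittig olefination of the unhindered C6 aldehyde with the non-stabilised ylide joins C5 to C6 without attack on the ester at low temperature; the alkene geometry (mainly Z) does not matter because the bond is saturated next, and C3, β to phosphorus, is untouched.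

Step 10
Reactants: 15 methyl (4R,6Z,8S)-9-(benzyloxy)-4-{[tert-butyl(diphenyl)silyl]oxymethyl}-4,8-dimethylnon-6-enoate
Product: 16 methyl (4S,8S)-4-{[tert-butyl(diphenyl)silyl]oxymethyl}-9-hydroxy-4,8-dimethylnonanoate
Conditions: H2 (1 atm), 10% Pd/C, EtOAc/EtOH, rt
Reagents that add atoms: none
Why: Catalytic hydrogenation saturates the only C=C bond and hydrogenolyses the benzyl ether in one operation, placed here because no other alkene is present yet (the C8 descriptor changes from R to S by CIP priority only).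

Step 11
Reactants: 16 methyl (4S,8S)-4-{[tert-butyl(diphenyl)silyl]oxymethyl}-9-hydroxy-4,8-dimethylnonanoate
Product: 17 methyl (4S,8S)-4-{[tert-butyl(diphenyl)silyl]oxymethyl}-4,8-dimethyl-9-oxononanoate
Conditions: Dess–Martin periodinane, CH2Cl2, 0 °C to rt
Reagents that add atoms: none
Why: Dess–Martin oxidation of the primary alcohol is near-neutral, which limits epimerisation of the α-methyl centre C3.

Step 12
Reactants: 17 methyl (4S,8S)-4-{[tert-butyl(diphenyl)silyl]oxymethyl}-4,8-dimethyl-9-oxononanoate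
Product: 18 methyl (4S,8S)-4-{[tert-butyl(diphenyl)silyl]oxymethyl}-4,8-dimethyldec-9-enoate
Conditions: Ph3PCH3Br, KN(SiMe3)2, THF, 0 °C; then 17, −78 to 0 °C
Reagents that add atoms: methyltriphenylphosphonium bromide, C[P+](c1ccccc1)(c1ccccc1)c1ccccc1.[Br-]
Why: Wittig methylenation at low temperature should convert the aldehyde into the C1=C2 vinyl group faster than C3 enolises, and the methyl ester is spared.

Step 13
Reactants: 18 methyl (4S,8S)-4-{[tert-butyl(diphenyl)silyl]oxymethyl}-4,8-dimethyldec-9-enoate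
Product: 19 (4S,8S)-4-{[tert-butyl(diphenyl)silyl]oxymethyl}-4,8-dimethyldec-9-enal
Conditions: iBu2AlH (1.1 equiv), CH2Cl2, −78 °C; MeOH, aq. KNa tartrate
Reagents that add atoms: none
Why: Partial hydride reduction of the methyl ester stops at the aldehyde because the aluminium hemiacetal collapses only on work-up.

Step 14
Reactants: 19 (4S,8S)-4-{[tert-butyl(diphenyl)silyl]oxymethyl}-4,8-dimethyldec-9-enal
Product: 20 (3RS,6S,10S)-6-{[tert-butyl(diphenyl)silyl]oxymethyl}-2,6,10-trimethyldodeca-1,11-dien-3-ol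
Conditions: CH2=C(CH3)MgBr, THF, −78 to 0 °C
Reagents that add atoms: isopropenylmagnesium bromide, C=C(C)[Mg]Br
Why: Grignard 1,2-addition to the aldehyde brings in C13, C14 and C15, and both C12 epimers are used because this centre disappears in the next step.

Step 15
Reactants: 20 (3RS,6S,10S)-6-{[tert-butyl(diphenyl)silyl]oxymethyl}-2,6,10-trimethyldodeca-1,11-dien-3-ol
Product: 23 methyl (4E,8S,12S)-8-{[tert-butyl(diphenyl)silyl]oxymethyl}-4,8,12-trimethyltetradeca-4,13-dienoate, via mixed orthoester 21 (not isolated), via ketene acetal 22 (not isolated)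
Conditions: MeC(OMe)3 (excess), EtCO2H (5 mol%), 125 °C, MeOH distilled off
Reagents that add atoms: trimethyl orthoacetate, CC(OC)(OC)OC
Why: In this Johnson–Claisen rearrangement the ketene acetal reacts through a chair [3,3] transition state with the C11 chain equatorial, which gives the E-C12=C13 alkene and the C16–C17 ester arm; the methyl ester is chosen so that the later methoxide step cannot scramble it.

Step 16
Reactants: 23 methyl (4E,8S,12S)-8-{[tert-butyl(diphenyl)silyl]oxymethyl}-4,8,12-trimethyltetradeca-4,13-dienoate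
Product: 24 methyl (4E,8S,12S)-8-(hydroxymethyl)-4,8,12-trimethyltetradeca-4,13-dienoate
Conditions: Bu4NF, THF, rt to 40 °C
Reagents that add atoms: none
Why: Fluoride-mediated silyl ether cleavage frees the neopentyl alcohol, and the C17 ester is too remote to lactonise.

Step 17
Reactants: 24 methyl (4E,8S,12S)-8-(hydroxymethyl)-4,8,12-trimethyltetradeca-4,13-dienoate
Product: 25 methyl (4E,8S,12S)-8-formyl-4,8,12-trimethyltetradeca-4,13-dienoate
Conditions: Dess–Martin periodinane, CH2Cl2, rt
Reagents that add atoms: none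
Why: Dess–Martin oxidation gives the α-quaternary aldehyde, which has no α-hydrogen and cannot epimerise.

Step 18
Reactants: 25 methyl (4E,8S,12S)-8-formyl-4,8,12-trimethyltetradeca-4,13-dienoate
Product: 26 methyl (4E,8S,12S)-4,8,12-trimethyl-8-[(1E)-3-oxobut-1-en-1-yl]tetradeca-4,13-dienoate
Conditions: (MeO)2P(O)CH2C(O)CH3, NaH, THF, 0 to 50 °C
Reagents that add atoms: dimethyl (2-oxopropyl)phosphonate, COP(=O)(CC(C)=O)OC
Why: Horner–Wadsworth–Emmons olefination with the β-ketophosphonate anion tolerates the hindered, non-enolisable aldehyde and should give the E-enone (C21=C22) under the usual thermodynamic control.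

Step 19
Reactants: 26 methyl (4E,8S,12S)-4,8,12-trimethyl-8-[(1E)-3-oxobut-1-en-1-yl]tetradeca-4,13-dienoate
Product: 27 methyl (4E,8S,12S)-4,8,12-trimethyl-8-[(1E)-3-methylbuta-1,3-dien-1-yl]tetradeca-4,13-dienoate
Conditions: Ph3PCH3Br, KN(SiMe3)2, THF, 0 °C
Reagents that add atoms: methyltriphenylphosphonium bromide, C[P+](c1ccccc1)(c1ccccc1)c1ccccc1.[Br-]
Why: Wittig methylenation of the enone carbonyl (1,2-addition of the non-stabilised ylide) gives the 2-methyl-1,3-diene without touching the E double bond or the ester.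

Step 20
Reactants: 27 methyl (4E,8S,12S)-4,8,12-trimethyl-8-[(1E)-3-methylbuta-1,3-dien-1-yl]tetradeca-4,13-dienoate; 1 but-3-en-2-one
Product: 28 methyl (4E,8S,12S)-8-[(1S,6R)-6-acetyl-3-methylcyclohex-2-en-1-yl]-4,8,12-trimethyltetradeca-4,13-dienoate
Conditions: (S)-3,3-diphenyl-1-(o-tolyl)tetrahydro-1H,3H-pyrrolo[1,2-c][1,3,2]oxazaborole (15 mol%), HNTf2 (12 mol%), CH2Cl2, −78 to −40 °C; Et3N quench
Reagents that add atoms: none
Why: In this cationic oxazaborolidine-catalysed Diels–Alder reaction of an acyclic enone, the 1-alkyl and 3-methyl groups of the diene both direct the acetyl carbon next to C21, the endo transition state gives the cis adduct, and the catalyst-defined Cα-Si face of the enone sets C21 as S (and C27 as R for the moment), the neighbouring C8 with a methyl and two CH2 arms having little bias of its own.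

Step 21
Reactants: 28 methyl (4E,8S,12S)-8-[(1S,6R)-6-acetyl-3-methylcyclohex-2-en-1-yl]-4,8,12-trimethyltetradeca-4,13-dienoate
Product: 29 methyl (4E,8S,12S)-8-[(1S,6S)-6-acetyl-3-methylcyclohex-2-en-1-yl]-4,8,12-trimethyltetradeca-4,13-dienoate
Conditions: NaOMe (0.3 equiv), MeOH, rt (after evaporation of excess 1)
Reagents that add atoms: none
Why: Base-mediated epimerisation through the ring-side enolate should equilibrate the acetyl-bearing C27 to the more stable trans isomer, C21 being non-enolisable and therefore fixed.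

Step 22
Reactants: 29 methyl (4E,8S,12S)-8-[(1S,6S)-6-acetyl-3-methylcyclohex-2-en-1-yl]-4,8,12-trimethyltetradeca-4,13-dienoate
Product: 30 methyl (4E,8S,12S)-4,8,12-trimethyl-8-[(1S,6S)-3-methyl-6-(prop-1-en-2-yl)cyclohex-2-en-1-yl]tetradeca-4,13-dienoate
Conditions: Ph3PCH3Br, KOtBu, THF, 0 °C to rt
Reagents that add atoms: methyltriphenylphosphonium bromide, C[P+](c1ccccc1)(c1ccccc1)c1ccccc1.[Br-]
Why: Wittig methylenation of the methyl ketone gives the isopropenyl group; any enolisation by the ylide only re-equilibrates C27 towards the same trans isomer, and the ester is far less electrophilic than the ketone.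

Step 23
Reactants: 30 methyl (4E,8S,12S)-4,8,12-trimethyl-8-[(1S,6S)-3-methyl-6-(prop-1-en-2-yl)cyclohex-2-en-1-yl]tetradeca-4,13-dienoate
Product: 31 (4E,8S,12S)-4,8,12-trimethyl-8-[(1S,6S)-3-methyl-6-(prop-1-en-2-yl)cyclohex-2-en-1-yl]tetradeca-4,13-dienal
Conditions: iBu2AlH (1.1 equiv), CH2Cl2, −78 °C; MeOH, aq. KNa tartrate
Reagents that add atoms: none
Why: Partial hydride reduction of the methyl ester to the aldehyde, as in step 13, leaves the four C=C bonds alone.

Step 24
Reactants: 31 (4E,8S,12S)-4,8,12-trimethyl-8-[(1S,6S)-3-methyl-6-(prop-1-en-2-yl)cyclohex-2-en-1-yl]tetradeca-4,13-dienal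
Product: 32 (3S,4S)-1-methyl-4-(prop-1-en-2-yl)-3-[(3S,7S,10E)-3,7,11,15-tetramethylhexadeca-1,10,14-trien-7-yl]cyclohex-1-ene (CNP0208273.1)
Conditions: iPrPPh3I, n-BuLi, THF, 0 °C; then 31, −78 °C to rt
Reagents that add atoms: isopropyltriphenylphosphonium iodide, CC(C)[P+](c1ccccc1)(c1ccccc1)c1ccccc1.[I-]
Why: Wittig olefination with the isopropylidene ylide converts the aldehyde into the C17=C18 alkene, for which no geometry arises, and completes the acid-sensitive 1,5-diene only after all acidic steps.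

**Compound list**

1 | but-3-en-2-one | CC(=O)C=C | starting material
2 | 2-(triisopropylsilyloxy)buta-1,3-diene | C=CC(=C)O[Si](C(C)C)(C(C)C)C(C)C | intermediate
3 | methacrolein | CC(=C)C=O | starting material
4 | (1R)-1-methyl-4-(triisopropylsilyloxy)cyclohex-3-ene-1-carbaldehyde | O=C[C@@]1(C)CC=C(O[Si](C(C)C)(C(C)C)C(C)C)CC1 | intermediate
5 | [(1R)-1-methyl-4-(triisopropylsilyloxy)cyclohex-3-en-1-yl]methanol | OC[C@@]1(C)CC=C(O[Si](C(C)C)(C(C)C)C(C)C)CC1 | intermediate
6 | tert-butyl{[(1R)-1-methyl-4-(triisopropylsilyloxy)cyclohex-3-en-1-yl]methoxy}diphenylsilane | CC(C)(C)[Si](c1ccccc1)(c1ccccc1)OC[C@@]1(C)CC=C(O[Si](C(C)C)(C(C)C)C(C)C)CC1 | intermediate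
7 | triisopropylsilyl (4R)-4-{[tert-butyl(diphenyl)silyl]oxymethyl}-6-hydroperoxy-6-methoxy-4-methylhexanoate (methoxy hydroperoxide, C6 epimers) | COC(OO)C[C@@](C)(CCC(=O)O[Si](C(C)C)(C(C)C)C(C)C)CO[Si](c1ccccc1)(c1ccccc1)C(C)(C)C | intermediate (not isolated)
8 | triisopropylsilyl (4R)-4-{[tert-butyl(diphenyl)silyl]oxymethyl}-4-methyl-6-oxohexanoate (silyl ester aldehyde) | O=CC[C@@](C)(CCC(=O)O[Si](C(C)C)(C(C)C)C(C)C)CO[Si](c1ccccc1)(c1ccccc1)C(C)(C)C | intermediate (not isolated)
9 | (4R)-4-{[tert-butyl(diphenyl)silyl]oxymethyl}-4-methyl-6-oxohexanoic acid | O=CC[C@@](C)(CCC(=O)O)CO[Si](c1ccccc1)(c1ccccc1)C(C)(C)C | intermediate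
10 | methyl (4R)-4-{[tert-butyl(diphenyl)silyl]oxymethyl}-4-methyl-6-oxohexanoate | O=CC[C@@](C)(CCC(=O)OC)CO[Si](c1ccccc1)(c1ccccc1)C(C)(C)C | intermediate
11 | (2R)-3-bromo-2-methylpropan-1-ol | OC[C@@H](C)CBr | starting material
12 | {[(2R)-3-bromo-2-methylpropoxy]methyl}benzene | c1ccccc1COC[C@@H](C)CBr | intermediate
13 | [(2R)-3-(benzyloxy)-2-methylpropyl]triphenylphosphonium bromide | c1ccccc1COC[C@@H](C)C[P+](c1ccccc1)(c1ccccc1)c1ccccc1.[Br-] | intermediate
14 | [(2R)-3-(benzyloxy)-2-methylpropylidene]triphenylphosphorane (phosphorus ylide) | c1ccccc1COC[C@@H](C)C=P(c1ccccc1)(c1ccccc1)c1ccccc1 | intermediate (not isolated)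
15 | methyl (4R,6Z,8S)-9-(benzyloxy)-4-{[tert-butyl(diphenyl)silyl]oxymethyl}-4,8-dimethylnon-6-enoate (mainly Z) | c1ccccc1COC[C@@H](C)/C=C\C[C@@](C)(CCC(=O)OC)CO[Si](c1ccccc1)(c1ccccc1)C(C)(C)C | intermediate
16 | methyl (4S,8S)-4-{[tert-butyl(diphenyl)silyl]oxymethyl}-9-hydroxy-4,8-dimethylnonanoate | OC[C@@H](C)CCC[C@@](C)(CCC(=O)OC)CO[Si](c1ccccc1)(c1ccccc1)C(C)(C)C | intermediate
17 | methyl (4S,8S)-4-{[tert-butyl(diphenyl)silyl]oxymethyl}-4,8-dimethyl-9-oxononanoate | O=C[C@@H](C)CCC[C@@](C)(CCC(=O)OC)CO[Si](c1ccccc1)(c1ccccc1)C(C)(C)C | intermediate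
18 | methyl (4S,8S)-4-{[tert-butyl(diphenyl)silyl]oxymethyl}-4,8-dimethyldec-9-enoate | C=C[C@@H](C)CCC[C@@](C)(CCC(=O)OC)CO[Si](c1ccccc1)(c1ccccc1)C(C)(C)C | intermediate
19 | (4S,8S)-4-{[tert-butyl(diphenyl)silyl]oxymethyl}-4,8-dimethyldec-9-enal | C=C[C@@H](C)CCC[C@@](C)(CCC=O)CO[Si](c1ccccc1)(c1ccccc1)C(C)(C)C | intermediate
20 | (3RS,6S,10S)-6-{[tert-butyl(diphenyl)silyl]oxymethyl}-2,6,10-trimethyldodeca-1,11-dien-3-ol | C=C[C@@H](C)CCC[C@@](C)(CCC(O)C(C)=C)CO[Si](c1ccccc1)(c1ccccc1)C(C)(C)C | intermediate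
21 | mixed orthoester of 20: the 3-(1,1-dimethoxyethoxy) derivative | C=C[C@@H](C)CCC[C@@](C)(CCC(OC(C)(OC)OC)C(C)=C)CO[Si](c1ccccc1)(c1ccccc1)C(C)(C)C | intermediate (not isolated)
22 | ketene acetal of 20: the 3-[(1-methoxyethenyl)oxy] derivative | C=C[C@@H](C)CCC[C@@](C)(CCC(OC(=C)OC)C(C)=C)CO[Si](c1ccccc1)(c1ccccc1)C(C)(C)C | intermediate (not isolated)
23 | methyl (4E,8S,12S)-8-{[tert-butyl(diphenyl)silyl]oxymethyl}-4,8,12-trimethyltetradeca-4,13-dienoate | C=C[C@@H](C)CCC[C@@](C)(CC/C=C(\C)CCC(=O)OC)CO[Si](c1ccccc1)(c1ccccc1)C(C)(C)C | intermediate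
24 | methyl (4E,8S,12S)-8-(hydroxymethyl)-4,8,12-trimethyltetradeca-4,13-dienoate | C=C[C@@H](C)CCC[C@@](C)(CC/C=C(\C)CCC(=O)OC)CO | intermediate
25 | methyl (4E,8S,12S)-8-formyl-4,8,12-trimethyltetradeca-4,13-dienoate | C=C[C@@H](C)CCC[C@@](C)(CC/C=C(\C)CCC(=O)OC)C=O | intermediate
26 | methyl (4E,8S,12S)-4,8,12-trimethyl-8-[(1E)-3-oxobut-1-en-1-yl]tetradeca-4,13-dienoate | C=C[C@@H](C)CCC[C@@](C)(CC/C=C(\C)CCC(=O)OC)/C=C/C(C)=O | intermediate
27 | methyl (4E,8S,12S)-4,8,12-trimethyl-8-[(1E)-3-methylbuta-1,3-dien-1-yl]tetradeca-4,13-dienoate | C=C[C@@H](C)CCC[C@@](C)(CC/C=C(\C)CCC(=O)OC)/C=C/C(C)=C | intermediate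
28 | methyl (4E,8S,12S)-8-[(1S,6R)-6-acetyl-3-methylcyclohex-2-en-1-yl]-4,8,12-trimethyltetradeca-4,13-dienoate (cis ring) | C=C[C@@H](C)CCC[C@@](C)(CC/C=C(\C)CCC(=O)OC)[C@H]1C=C(C)CC[C@H]1C(C)=O | intermediate
29 | methyl (4E,8S,12S)-8-[(1S,6S)-6-acetyl-3-methylcyclohex-2-en-1-yl]-4,8,12-trimethyltetradeca-4,13-dienoate (trans ring) | C=C[C@@H](C)CCC[C@@](C)(CC/C=C(\C)CCC(=O)OC)[C@H]1C=C(C)CC[C@@H]1C(C)=O | intermediate
30 | methyl (4E,8S,12S)-4,8,12-trimethyl-8-[(1S,6S)-3-methyl-6-(prop-1-en-2-yl)cyclohex-2-en-1-yl]tetradeca-4,13-dienoate | C=C[C@@H](C)CCC[C@@](C)(CC/C=C(\C)CCC(=O)OC)[C@H]1C=C(C)CC[C@@H]1C(=C)C | intermediate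
31 | (4E,8S,12S)-4,8,12-trimethyl-8-[(1S,6S)-3-methyl-6-(prop-1-en-2-yl)cyclohex-2-en-1-yl]tetradeca-4,13-dienal | C=C[C@@H](C)CCC[C@@](C)(CC/C=C(\C)CCC=O)[C@H]1C=C(C)CC[C@@H]1C(=C)C | intermediate
32 | (3S,4S)-1-methyl-4-(prop-1-en-2-yl)-3-[(3S,7S,10E)-3,7,11,15-tetramethylhexadeca-1,10,14-trien-7-yl]cyclohex-1-ene | C=C[C@@H](C)CCC[C@@](C)(CC/C=C(\C)CCC=C(C)C)[C@H]1C=C(C)CC[C@@H]1C(=C)C | target

**Step count and risks**

Total: 24 steps. Longest linear sequence: 22 steps (steps 1–6 and 9–24, from but-3-en-2-one); steps 7 and 8 form the two-step side branch.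

Step 20 (second cycloaddition). What may go wrong: insufficient facial or endo selectivity of the catalyst-bound enone towards a diene whose reacting terminus carries a quaternary carbon, or acid-induced loss of the diene before it reacts; either would leave C21 epimers that cannot be separated later. Fallback with auxiliary control in place of catalyst control: setting out from 27, cycloaddition with (4S)-4-benzyl-3-(prop-2-enoyl)-1,3-oxazolidin-2-one and Et2AlCl (CH2Cl2, −78 °C) should give the imide F1. The Al-chelated s-cis acrylimide is attacked on its Cα-Si face, opposite the benzyl group, in the endo mode, which gives the same C21 and C27 configurations as in 28. Aminolysis with MeONHMe·HCl/AlMe3 at −15 °C then gives the N-methoxy-N-methylamide F2, and MeMgBr (THF, −40 °C) gives the cis ketone, so the route is rejoined at 28.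

Step 5 (ozonolysis). What may go wrong: over-oxidation past the enol ether, incomplete release of the acid from its silyl ester, or aldol loss of the aldehyde acid during the fluoride treatment. Fallback with a two-stage ketol cleavage: setting out from 6, dihydroxylation of the enol ether with OsO4 (cat.) and N-methylmorpholine N-oxide (acetone/H2O) should give, with loss of the silanol, the α-hydroxy ketone F3 (hydroxyl on C6, ketone at C12). Pb(OAc)4 in MeOH/PhH at 0 °C then cleaves the C6–C12 bond to the C6 aldehyde and the C12 methyl ester in one operation, so the route is rejoined at 10.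

Step 21 (epimerisation). What may go wrong: the hindered ring CH of the methyl ketone equilibrates slowly while the methyl side enolises and condenses, so that cis material survives and is carried into an inseparable isopropenyl epimer. Fallback that moves the equilibration to the aldehyde oxidation level, where only C27 can enolise: setting out from 27, iminium-catalysed cycloaddition with acrolein using (5S)-5-benzyl-2,2,3-trimethylimidazolidin-4-one hydrochloride (first-generation imidazolidinone catalyst, or its antipode if the sense is reversed; MeCN/H2O, −10 °C) should give the cis aldehyde F4. DBU in CH2Cl2 equilibrates it to the trans aldehyde F5, MeMgBr (THF, −78 °C) gives the carbinol F6, and Dess–Martin oxidation gives the trans ketone, so the route is rejoined at 29.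

**Further compounds**

F1 | step 20 | methyl (4E,8S,12S)-8-[(1S,6R)-6-{[(4S)-4-benzyl-2-oxo-1,3-oxazolidin-3-yl]carbonyl}-3-methylcyclohex-2-en-1-yl]-4,8,12-trimethyltetradeca-4,13-dienoate | C=C[C@@H](C)CCC[C@@](C)(CC/C=C(\C)CCC(=O)OC)[C@H]1C=C(C)CC[C@H]1C(=O)N1[C@@H](Cc2ccccc2)COC1=O
F2 | step 20 | methyl (4E,8S,12S)-8-{(1S,6R)-6-[methoxy(methyl)carbamoyl]-3-methylcyclohex-2-en-1-yl}-4,8,12-trimethyltetradeca-4,13-dienoate | C=C[C@@H](C)CCC[C@@](C)(CC/C=C(\C)CCC(=O)OC)[C@H]1C=C(C)CC[C@H]1C(=O)N(C)OC
F3 | step 5 | (2RS,4R)-4-{[tert-butyl(diphenyl)silyl]oxymethyl}-2-hydroxy-4-methylcyclohexan-1-one | OC1C[C@@](C)(CCC1=O)CO[Si](c2ccccc2)(c2ccccc2)C(C)(C)C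
F4 | step 21 | methyl (4E,8S,12S)-8-[(1S,6R)-6-formyl-3-methylcyclohex-2-en-1-yl]-4,8,12-trimethyltetradeca-4,13-dienoate | C=C[C@@H](C)CCC[C@@](C)(CC/C=C(\C)CCC(=O)OC)[C@H]1C=C(C)CC[C@H]1C=O
F5 | step 21 | methyl (4E,8S,12S)-8-[(1S,6S)-6-formyl-3-methylcyclohex-2-en-1-yl]-4,8,12-trimethyltetradeca-4,13-dienoate | C=C[C@@H](C)CCC[C@@](C)(CC/C=C(\C)CCC(=O)OC)[C@H]1C=C(C)CC[C@@H]1C=O
F6 | step 21 | methyl (4E,8S,12S)-8-[(1S,6S)-6-(1-hydroxyethyl)-3-methylcyclohex-2-en-1-yl]-4,8,12-trimethyltetradeca-4,13-dienoate (carbinol epimers) | C=C[C@@H](C)CCC[C@@](C)(CC/C=C(\C)CCC(=O)OC)[C@H]1C=C(C)CC[C@@H]1C(C)O
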